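The dimethylpyran on ring B is disconnected at two bonds: C3'–CH= and O2'–CMe2 lead back to a ring B phenol and 3-methylbut-2-enal. In the forward direction, one operation joins the C5 aldehyde to the finished (3R)-6-prenylisoflavan as a formal [3+3] annulation. It runs through a boron-templated ortho-aldol, loss of PhBO to an ortho-quinone methide, and an oxa-6π electrocyclisation. The step relies on O2' being the only free phenol. C3', lying between O2' and O4', is its only open ortho carbon, because C1' carries C3 of ring C. The precursor is the 7,4'-bis-silyl ether with the 2'-OH free. C3 is set earlier by a transfer-hydrogenation cascade on a 6-bromoisoflavone.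

Key step: step 6

Remark on the chemistry: isoflavan numbering is used (ring A = C5 to C8, ring C = O1 to C4, ring B = C1' to C6'). The stereocentre C3 of the target is R (C2 > C1' > C4 > H).

Step 1
Reactants: 1 4-bromoresorcinol; 2 2,4-dimethoxyphenylacetic acid
Product: 4 6-bromo-3-(2,4-dimethoxyphenyl)-7-hydroxy-4H-chromen-4-one, via deoxybenzoin 3 (not isolated)
Conditions: BF3·OEt2 (solvent), 85 °C; then DMF, MsCl, 70 °C
Reagents that add atoms: N,N-dimethylformamide CN(C)C=O
Why: Friedel–Crafts acylation should occur at the only unhindered activated carbon of 1 (ortho to one OH, para to the other), and Vilsmeier-type formylation of the active methylene of 3 followed by cyclodehydration onto the chelated ortho-OH closes the chromone (one-pot deoxybenzoin isoflavone synthesis).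

Step 2
Reactants: 4 6-bromo-3-(2,4-dimethoxyphenyl)-7-hydroxy-4H-chromen-4-one
Product: 8 (3R)-6-bromo-3-(2,4-dimethoxyphenyl)chroman-7-ol, via racemic isoflavanone 5 (not isolated), via cis-isoflavan-4-ol 6 (not isolated), via para-quinone methide 7 (not isolated)
Conditions: RuCl[(R,R)-TsDPEN](p-cymene) (3 mol %), HCO2H/Et3N (5:2), EtOAc, 45 °C
Reagents that add atoms: none
Why: In this Noyori-type asymmetric transfer hydrogenation cascade, Ru–H first saturates the polarised C2=C3 bond, 5 racemises through its enol while the R,R catalyst reduces only the 3R antipode quickly to the 4R cis-carbinol 6 (dynamic kinetic resolution, usual aryl-ketone face model), and the free 7-OH then expels water to 7, whose conjugate reduction at C4 leaves C3 as R.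

Step 3
Reactants: 8 (3R)-6-bromo-3-(2,4-dimethoxyphenyl)chroman-7-ol
Product: 9 4-[(3R)-6-bromo-7-hydroxychroman-3-yl]benzene-1,3-diol
Conditions: BBr3 (4 equiv), CH2Cl2, −78 °C to 0 °C
Reagents that add atoms: none
Why: Lewis-acid ether cleavage with BBr3 should remove both aryl methyl ethers faster than it opens the O1–C2 bond of ring C, no alkene is present yet, and C3 has no acidic or ionisable handle, so its configuration is kept.

Step 4
Reactants: 9 4-[(3R)-6-bromo-7-hydroxychroman-3-yl]benzene-1,3-diol
Product: 10 2-[(3R)-6-bromo-7-(tert-butyldimethylsilyloxy)chroman-3-yl]-5-(tert-butyldimethylsilyloxy)phenol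
Conditions: TBSCl (2.05 equiv), imidazole, CH2Cl2/DMF, −20 °C to 0 °C
Reagents that add atoms: tert-butyldimethylsilyl chloride CC(C)(C)[Si](C)(C)Cl
Why: In this kinetic, sterically governed silyl ether protection, O7 is the most acidic phenol (ortho bromine) and O4' has two ortho hydrogens, whereas O2' is shielded by the secondary carbon C3 of ring C, so two equivalents of the bulky chlorosilane at low temperature should leave only the 2'-OH free.

Step 5
Reactants: 10 2-[(3R)-6-bromo-7-(tert-butyldimethylsilyloxy)chroman-3-yl]-5-(tert-butyldimethylsilyloxy)phenol; 11 tributyl(3-methylbut-2-en-1-yl)stannane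
Product: 12 5-(tert-butyldimethylsilyloxy)-2-[(3R)-7-(tert-butyldimethylsilyloxy)-6-(3-methylbut-2-en-1-yl)chroman-3-yl]phenol
Conditions: Pd(PPh3)4 (10 mol %), DMF, 100 °C
Reagents that add atoms: none
Why: In this Stille coupling, zerovalent palladium inserts into the C6–Br bond and the allylstannane transfers its CH2 terminus, so the linear prenyl group should result, and the neutral medium tolerates the free phenol and both silyl ethers.

Step 6
Reactants: 12 5-(tert-butyldimethylsilyloxy)-2-[(3R)-7-(tert-butyldimethylsilyloxy)-6-(3-methylbut-2-en-1-yl)chroman-3-yl]phenol; 13 3-methylbut-2-enal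
Product: 16 7,4'-bis(tert-butyldimethylsilyl) ether of the target, via benzodioxaborin 14 (not isolated), via ortho-quinone methide 15 (not isolated)
Conditions: 13 (3 equiv), PhB(OH)2 (1.2 equiv), EtCO2H (0.3 equiv), toluene, reflux, Dean–Stark
Reagents that add atoms: none
Why: The 2'-OH of 12 esterifies PhB(OH)2, the boron binds the carbonyl oxygen of 13, and a closed six-membered transition state delivers the aldehyde carbon to the ortho carbon C3' to give benzodioxaborin 14 (first bond, C3'–CH). On heating, 14 loses PhBO in a retro-[4+2] to the vinylogous ortho-quinone methide 15, an s-cis 1-oxatriene whose thermal disrotatory oxa-6π electrocyclisation joins O2' to the CMe2 terminus (second bond) and restores the aromaticity of ring B. The closest known reaction type is the phenylboronic acid-mediated formal [3+3] chromene annulation of phenols with 3-methylbut-2-enal, the templated relative of the amine-catalysed Knoevenagel/electrocyclisation sequence. The one ring closed is the six-membered pyran, and it closes by a pericyclic 6π process, not by an ionic exo or endo attack. No stereocentre is created, because the new sp3 carbon carries two methyl groups, and C3 is remote and not enolisable. Site selectivity rests on the substrate: O2' is the only free phenol, C1' is blocked by ring C so C3' is its only ortho carbon, the boron tether cannot reach the para carbon C5', and the silyl ethers on O7 and O4' shut off C8 of ring A and closure onto O4'.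

Step 7
Reactants: 16 7,4'-bis(tert-butyldimethylsilyl) ether of the target
Product: 17 8-[(3R)-7-hydroxy-6-(3-methylbut-2-en-1-yl)chroman-3-yl]-2,2-dimethyl-2H-chromen-5-ol (target)
Conditions: TBAF (2.2 equiv), AcOH (2.2 equiv), THF, 0 °C
Reagents that add atoms: none
Why: Fluoride-driven cleavage of aryl silyl ethers, buffered by AcOH, is neutral enough to spare the prenyl group ortho to the freed 7-OH, the chromene double bond and the C3 stereocentre.

Compound list
1 | 4-bromoresorcinol | Oc1ccc(Br)c(O)c1 | starting material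
2 | 2,4-dimethoxyphenylacetic acid | COc1ccc(CC(=O)O)c(OC)c1 | starting material
3 | 1-(5-bromo-2,4-dihydroxyphenyl)-2-(2,4-dimethoxyphenyl)ethan-1-one (deoxybenzoin) | COc1ccc(CC(=O)c2cc(Br)c(O)cc2O)c(OC)c1 | intermediate
4 | 6-bromo-3-(2,4-dimethoxyphenyl)-7-hydroxy-4H-chromen-4-one | COc1ccc(-c2coc3cc(O)c(Br)cc3c2=O)c(OC)c1 | intermediate
5 | racemic 6-bromo-3-(2,4-dimethoxyphenyl)-7-hydroxychroman-4-one | COc1ccc(C2COc3cc(O)c(Br)cc3C2=O)c(OC)c1 | intermediate
6 | (3R,4R)-6-bromo-3-(2,4-dimethoxyphenyl)chromane-4,7-diol (cis) | Brc1cc2c(cc1O)OC[C@@H](c1ccc(OC)cc1OC)[C@H]2O | intermediate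
7 | (3R)-6-bromo-3-(2,4-dimethoxyphenyl)-2,3-dihydro-7H-chromen-7-one (para-quinone methide) | O=C1C=C2OC[C@@H](c3ccc(OC)cc3OC)C=C2C=C1Br | intermediate
8 | (3R)-6-bromo-3-(2,4-dimethoxyphenyl)chroman-7-ol | Brc1cc2c(cc1O)OC[C@@H](c1ccc(OC)cc1OC)C2 | intermediate
9 | 4-[(3R)-6-bromo-7-hydroxychroman-3-yl]benzene-1,3-diol | Brc1cc2c(cc1O)OC[C@@H](c1ccc(O)cc1O)C2 | intermediate
10 | 2-[(3R)-6-bromo-7-(tert-butyldimethylsilyloxy)chroman-3-yl]-5-(tert-butyldimethylsilyloxy)phenol | Brc1cc2c(cc1O[Si](C)(C)C(C)(C)C)OC[C@@H](c1ccc(O[Si](C)(C)C(C)(C)C)cc1O)C2 | intermediate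
11 | tributyl(3-methylbut-2-en-1-yl)stannane | CCCC[Sn](CCCC)(CCCC)CC=C(C)C | starting material
12 | 5-(tert-butyldimethylsilyloxy)-2-[(3R)-7-(tert-butyldimethylsilyloxy)-6-(3-methylbut-2-en-1-yl)chroman-3-yl]phenol | CC(C)=CCc1cc2c(cc1O[Si](C)(C)C(C)(C)C)OC[C@@H](c1ccc(O[Si](C)(C)C(C)(C)C)cc1O)C2 | intermediate
13 | 3-methylbut-2-enal | CC(C)=CC=O | starting material
14 | 4-(2-methylprop-1-enyl)-2-phenyl-4H-1,3,2-benzodioxaborin built on O2'/C3' of 12 (carbinol carbon unassigned) | CC(C)=CCc1cc2c(cc1O[Si](C)(C)C(C)(C)C)OC[C@@H](c1ccc(O[Si](C)(C)C(C)(C)C)c3c1OB(c1ccccc1)OC3C=C(C)C)C2 | intermediate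
15 | ortho-quinone methide of ring B (C2'=O, C3'=CH–CH=CMe2) | CC(C)=CCc1cc2c(cc1O[Si](C)(C)C(C)(C)C)OC[C@@H](C1=CC=C(O[Si](C)(C)C(C)(C)C)C(=CC=C(C)C)C1=O)C2 | intermediate
16 | tert-butyl-[[8-[(3R)-7-(tert-butyldimethylsilyloxy)-6-(3-methylbut-2-en-1-yl)chroman-3-yl]-2,2-dimethyl-2H-chromen-5-yl]oxy]dimethylsilane | CC(C)=CCc1cc2c(cc1O[Si](C)(C)C(C)(C)C)OC[C@@H](c1ccc(O[Si](C)(C)C(C)(C)C)c3c1OC(C)(C)C=C3)C2 | intermediate
17 | 8-[(3R)-7-hydroxy-6-(3-methylbut-2-en-1-yl)chroman-3-yl]-2,2-dimethyl-2H-chromen-5-ol | CC(C)=CCc1cc2c(cc1O)OC[C@@H](c1ccc(O)c3c1OC(C)(C)C=C3)C2 | target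

Total step count: 7. Longest linear sequence: 7 steps (from 1 or 2 to 17).

Steps most likely to fail

Step 6. C–C bond formation at the crowded C3', between O2' and the silyloxy group on C4', may be slow, so that self-condensation of the aldehyde or loss of a silyl group overtakes the annulation. The fallback sets out from 12 and comes back at 16. O-alkylation of the 2'-OH with 3-chloro-3-methylbut-1-yne (CuCl2 cat., DBU, MeCN, 0 °C) should give the aryl 1,1-dimethylpropargyl ether F1. Heating it in N,N-diethylaniline at 180 °C should trigger an aromatic propargyl Claisen rearrangement onto C3', a [1,5]-H shift to the same quinone methide 15, and electrocyclisation to 16. The carbon is delivered intramolecularly, which makes this path less sensitive to crowding.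

Step 4. Discrimination between the three phenols may be poor, with silylation of O2' or incomplete silylation of O7 next to bromine. The fallback sets out from 9 and comes back at 10, and it hides O2' in a temporary ring instead of relying on rate differences. DDQ in dioxane should abstract hydride from C4 (para to the free 7-OH), and the 2'-OH should trap the quinone methide to give the cis-fused pterocarpan diol F2. Exhaustive silylation (excess TBSCl, imidazole, DMF) should then give the bis-silyl pterocarpan F3. Ionic hydrogenation (Et3SiH, TFA, CH2Cl2, 0 °C) should reopen the benzylic C4–O2' bond to 10, with C3 untouched.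

Step 2. The cascade may stall before the deoxygenation, or enantiopurity may be lost by tautomerisation of the quinone methide to the achiral isoflav-3-ene. The fallback sets out from 4 and comes back at 8, and it replaces the dynamic kinetic resolution by face-selective hydrogenation of an achiral alkene. NaBH4 in THF/EtOH should give the stereoisomeric isoflavan-4-ol mixture F4. TsOH in toluene at 80 °C should dehydrate it to the isoflav-3-ene F5. Asymmetric hydrogenation with [Ir(cod)(tBu-PHOX)]BArF (H2, 50 bar, CH2Cl2), with the ligand antipode chosen for the 3R product, should give 8 with the aryl bromide intact.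

Further compounds
F1 | step 6 | 2'-O-(2-methylbut-3-yn-2-yl) ether of 12 | CC(C)=CCc1cc2c(cc1O[Si](C)(C)C(C)(C)C)OC[C@@H](c1ccc(O[Si](C)(C)C(C)(C)C)cc1OC(C)(C)C#C)C2
F2 | step 4 | (6aR,11aR)-2-bromo-6a,11a-dihydro-6H-benzofuro[3,2-c]chromene-3,9-diol | Oc1cc2OC[C@H]3c4ccc(O)cc4O[C@H]3c2cc1Br
F3 | step 4 | (6aR,11aR)-2-bromo-3,9-bis(tert-butyldimethylsilyloxy)-6a,11a-dihydro-6H-benzofuro[3,2-c]chromene | CC(C)(C)[Si](C)(C)Oc1cc2OC[C@H]3c4ccc(O[Si](C)(C)C(C)(C)C)cc4O[C@H]3c2cc1Br
F4 | step 2 | 6-bromo-3-(2,4-dimethoxyphenyl)chromane-4,7-diol (mixture of stereoisomers) | COc1ccc(C2COc3cc(O)c(Br)cc3C2O)c(OC)c1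
F5 | step 2 | 6-bromo-3-(2,4-dimethoxyphenyl)-2H-chromen-7-ol | COc1ccc(C2=Cc3cc(Br)c(O)cc3OC2)c(OC)c1
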